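**Retrosynthetic overview**
1. The anti-1,3-diol is traced back to (S)-[10]-gingerol 11: the C3 carbinol comes from a hydroxyl-directed 1,3-anti reduction of the C3 ketone, after hydrogenolysis of two benzyl ethers.
2. Key disconnection: the bond between the arene carbon para to the phenol oxygen and benzylic C1, made by palladium-catalysed ring-opening cross-coupling of cyclopropanol 7 (a ketone homoenolate) with aryl bromide 8.
3. Enabling feature: the two methylenes C1 and C2 between the guaiacyl (4-hydroxy-3-methoxyphenyl) ring and oxygen-bearing C3 form a β-aryl carbonyl pattern. C1, C2 and C3 are folded into a temporary cyclopropanol whose two ring CH2 groups are equivalent, so strain release drives the coupling and no regiochemical question arises.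
4. Cyclopropanol 7 comes from a Kulinkovich reaction of O-benzylated methyl (S)-3-hydroxydodecanoate; the C5 stereocenter comes from a Noyori hydrogenation of methyl 3-oxododecanoate, made from decanoyl chloride and Meldrum's acid.
5. Ring order: the benzene ring is bought; the only ring built is the cyclopropane (step 4), and it is opened again in step 5.

Key step: step 5

Remark: the SMILES is read as (3S,5S)-1-(4-hydroxy-3-methoxyphenyl)tetradecane-3,5-diol, the 1,3-anti diol; C1 to C14 below number the tetradecane chain, C1 being the benzylic carbon.

**Step 1**
Reactants: 1 decanoyl chloride; 2 Meldrum's acid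
Product: 4 methyl 3-oxododecanoate, via acyl Meldrum's acid 3 (not isolated)
Conditions: pyridine, CH2Cl2, 0 °C to rt; then MeOH, reflux
Reagents that add atoms: methanol, CO
Why: C-acylation of Meldrum's acid followed by alcoholysis of the acyl Meldrum's acid 3 (ring opening by methanol, loss of acetone and decarboxylation) is the standard acyl Meldrum's acid route to β-keto esters.

**Step 2**
Reactants: 4 methyl 3-oxododecanoate
Product: 5 methyl (3S)-3-hydroxydodecanoate
Conditions: H2 (50 bar), RuCl2[(S)-BINAP] (0.2 mol %), MeOH, 50 °C
Reagents that add atoms: none
Why: Noyori asymmetric hydrogenation, in which the β-keto ester chelates divalent ruthenium through both carbonyl oxygen atoms and the (S)-BINAP ligand directs hydride to the ketone face that gives the (3S) alcohol, so the stereocenter that becomes C5 of the target is set by catalyst control.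

**Step 3**
Reactants: 5 methyl (3S)-3-hydroxydodecanoate
Product: 6 methyl (3S)-3-(benzyloxy)dodecanoate
Conditions: BnOC(=NH)CCl3, TfOH (cat.), cyclohexane/CH2Cl2 (2:1), 0 °C to rt
Reagents that add atoms: benzyl 2,2,2-trichloroacetimidate, N=C(OCc1ccccc1)C(Cl)(Cl)Cl
Why: Acid-catalysed trichloroacetimidate benzylation avoids the basic conditions under which a β-hydroxy ester would undergo retro-aldol cleavage or elimination, and the benzyl ether later keeps the secondary alcohol from being oxidised by palladium in step 5.

**Step 4**
Reactants: 6 methyl (3S)-3-(benzyloxy)dodecanoate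
Product: 7 1-[(2S)-2-(benzyloxy)undecyl]cyclopropan-1-ol
Conditions: EtMgBr (3.0 equiv, slow addition), Ti(OiPr)4 (0.2 equiv), THF, 0 °C to rt
Reagents that add atoms: ethylmagnesium bromide, CC[Mg]Br
Why: Kulinkovich cyclopropanation, in which the titanacyclopropane generated from EtMgBr and catalytic Ti(OiPr)4 acts as a 1,2-dicarbanion equivalent that adds twice to the ester carbonyl and expels methoxide, should give the 1-substituted cyclopropanol without touching the benzyloxy-bearing stereocenter.

**Step 5**
Reactants: 7 1-[(2S)-2-(benzyloxy)undecyl]cyclopropan-1-ol (1.2 equiv); 8 1-(benzyloxy)-4-bromo-2-methoxybenzene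
Product: 10 (5S)-5-(benzyloxy)-1-[4-(benzyloxy)-3-methoxyphenyl]tetradecan-3-one, via arylpalladium homoenolate 9 (not isolated)
Conditions: Pd(OAc)2 (5 mol %), XPhos (2-dicyclohexylphosphino-2',4',6'-triisopropylbiphenyl, 10 mol %), Cs2CO3 (2 equiv), toluene, 80 °C
Reagents that add atoms: none
Why: Palladium-catalysed ring-opening cross-coupling of a cyclopropanol with an aryl bromide (ketone homoenolate arylation) is an established reaction type for 1-alkylcyclopropanols, and 7 is an ordinary member of that class. Zerovalent palladium inserts into the C–Br bond of 8, the cyclopropanolate of 7 replaces bromide on divalent palladium, strain-driven β-carbon elimination opens the three-membered ring to the arylpalladium homoenolate 9, and C(sp3)–C(sp2) reductive elimination joins the arene carbon para to the benzyloxy group to C1. In this one operation the full C14 chain, the C3 carbonyl and the protected guaiacyl ring are assembled from two much simpler pieces, so that only deprotection and one reduction remain. No ring is closed (the temporary cyclopropane is opened) and no stereocenter is formed; C5 lies outside the reacting atoms and, as a benzyl ether, can neither be oxidised by palladium nor undergo retro-aldol cleavage. Site selectivity is built into the substrates, because the two ring CH2 groups of 7 are equivalent, so either C–C cleavage gives the same homoenolate, and the bromine atom of 8 fixes the position on the arene. The selectivity that must be won is reductive elimination over β-hydride elimination from 9; chelation of palladium by the ketone oxygen of the homoenolate in a five-membered ring disfavours the syn-coplanar geometry for β-hydride elimination, the bulky electron-rich XPhos speeds reductive elimination, and the mild heterogeneous carbonate base limits E1cB loss of benzyl alcohol from the product.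

**Step 6**
Reactants: 10 (5S)-5-(benzyloxy)-1-[4-(benzyloxy)-3-methoxyphenyl]tetradecan-3-one
Product: 11 (5S)-5-hydroxy-1-(4-hydroxy-3-methoxyphenyl)tetradecan-3-one, (S)-[10]-gingerol
Conditions: H2 (1 atm), 10% Pd/C, EtOAc, rt
Reagents that add atoms: none
Why: Catalytic hydrogenolysis should cleave the aryl and the secondary alkyl benzyl ether under neutral conditions that neither dehydrate the β-hydroxy ketone nor reduce the isolated aliphatic ketone.

**Step 7**
Reactants: 11 (5S)-5-hydroxy-1-(4-hydroxy-3-methoxyphenyl)tetradecan-3-one
Product: 13 (3S,5S)-1-(4-hydroxy-3-methoxyphenyl)tetradecane-3,5-diol, via alkoxydiacetoxyborohydride 12 (not isolated)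
Conditions: Me4NBH(OAc)3 (5 equiv), MeCN/AcOH (1:1), −30 to −20 °C
Reagents that add atoms: none
Why: Evans–Saksena 1,3-anti reduction, in which the C5 hydroxyl exchanges with an acetate on boron to give the alkoxydiacetoxyborohydride 12 that delivers hydride intramolecularly to the acid-activated C3 ketone through a chair-like six-membered transition state, so the existing (5S) center should set the new (3S) center anti to it.

**Compound list**
1 | decanoyl chloride | CCCCCCCCCC(=O)Cl | starting material
2 | Meldrum's acid (2,2-dimethyl-1,3-dioxane-4,6-dione) | CC1(C)OC(=O)CC(=O)O1 | starting material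
3 | 5-(1-hydroxydecylidene)-2,2-dimethyl-1,3-dioxane-4,6-dione (acyl Meldrum's acid, enol form; not isolated) | CCCCCCCCCC(O)=C1C(=O)OC(C)(C)OC1=O | intermediate
4 | methyl 3-oxododecanoate | CCCCCCCCCC(=O)CC(=O)OC | intermediate
5 | methyl (3S)-3-hydroxydodecanoate | CCCCCCCCC[C@H](O)CC(=O)OC | intermediate
6 | methyl (3S)-3-(benzyloxy)dodecanoate | CCCCCCCCC[C@H](OCc1ccccc1)CC(=O)OC | intermediate
7 | 1-[(2S)-2-(benzyloxy)undecyl]cyclopropan-1-ol | CCCCCCCCC[C@H](OCc1ccccc1)CC1(O)CC1 | intermediate
8 | 1-(benzyloxy)-4-bromo-2-methoxybenzene | COc1cc(Br)ccc1OCc1ccccc1 | starting material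
9 | [4-(benzyloxy)-3-methoxyphenyl][(5S)-5-(benzyloxy)-3-oxotetradecyl]palladium, the arylpalladium homoenolate (divalent palladium; XPhos ligand not drawn; not isolated) | CCCCCCCCC[C@H](OCc1ccccc1)CC(=O)CC[Pd]c1ccc(OCc2ccccc2)c(OC)c1 | intermediate
10 | (5S)-5-(benzyloxy)-1-[4-(benzyloxy)-3-methoxyphenyl]tetradecan-3-one | CCCCCCCCC[C@H](OCc1ccccc1)CC(=O)CCc1ccc(OCc2ccccc2)c(OC)c1 | intermediate
11 | (5S)-5-hydroxy-1-(4-hydroxy-3-methoxyphenyl)tetradecan-3-one, (S)-[10]-gingerol | CCCCCCCCC[C@H](O)CC(=O)CCc1ccc(O)c(OC)c1 | intermediate
12 | tetramethylammonium diacetoxy{[(5S)-1-(4-hydroxy-3-methoxyphenyl)-3-oxotetradecan-5-yl]oxy}hydroborate (not isolated) | C[N+](C)(C)C.CCCCCCCCC[C@H](O[BH-](OC(C)=O)OC(C)=O)CC(=O)CCc1ccc(O)c(OC)c1 | intermediate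
13 | (3S,5S)-1-(4-hydroxy-3-methoxyphenyl)tetradecane-3,5-diol | CCCCCCCCC[C@H](O)C[C@@H](O)CCc1ccc(O)c(OC)c1 | target

**Step count**
Total steps: 7. Longest linear sequence: 7 steps (1 to 13); aryl bromide 8 is bought and enters at step 5.

**Steps most likely to fail**

Step 5. What may go wrong: β-hydride elimination from the palladium homoenolate outrunning reductive elimination, slow oxidative addition into the electron-rich C–Br bond, α-arylation of the product ketone, or base-induced β-elimination of the benzyloxy group. The fallback forms the same aryl–C1 bond by conjugate addition instead of cross-coupling and sets out from 7. The threatening β-hydride elimination is made the intended path by aerobic palladium-catalysed oxidative ring opening (Pd(OAc)2, pyridine, O2, toluene, 80 °C), which should give (5S)-5-(benzyloxy)tetradec-1-en-3-one F1. Rhodium-catalysed 1,4-addition of commercial [4-(benzyloxy)-3-methoxyphenyl]boronic acid ([RhCl(cod)]2, aq. KOH, 1,4-dioxane, rt to 50 °C; Hayashi–Miyaura type) then places the aryl group on the terminal alkene carbon, and the route is rejoined at 10.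

Step 4. What may go wrong: direct double addition of the Grignard reagent to the ester when titanium turnover is slow, and base-induced β-elimination of the benzyloxy group from the ester enolate. The fallback bypasses the cyclopropanol, uses an allylic alcohol as the homoenolate equivalent and sets out from 6. Reduction with DIBAL-H (toluene, −78 °C) should give (3S)-3-(benzyloxy)dodecanal F2. Addition of vinylmagnesium bromide (THF, −78 °C) should give (5S)-5-(benzyloxy)tetradec-1-en-3-ol F3 as both C3 epimers, which is of no consequence because C3 becomes a carbonyl. Heck arylation with 8 (Pd(OAc)2, Bu4NCl, NaHCO3, DMF, 90 °C) delivers the aryl group to the terminal alkene carbon; β-hydride elimination toward the carbinol carbon and enol-to-ketone tautomerisation should then give the ketone, and the route is rejoined at 10.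

Step 7. What may go wrong: erosion of facial selectivity through competing non-directed intermolecular hydride transfer in this conformationally free chain. The fallback sets out from 11 and uses an Evans–Tishchenko reduction (SmI2 (30 mol %), acetaldehyde (excess), THF, −10 °C). The hemiacetal formed from the C5 hydroxyl and the aldehyde delivers hydride to C3 within a samarium chelate, which should give the anti monoester (3S,5S)-3-hydroxy-1-(4-hydroxy-3-methoxyphenyl)tetradecan-5-yl acetate F4. Methanolysis (K2CO3, MeOH, rt) then returns to the route at 13.

**Further compounds**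
F1 | step 5 | (5S)-5-(benzyloxy)tetradec-1-en-3-one | CCCCCCCCC[C@H](OCc1ccccc1)CC(=O)C=C
F2 | step 4 | (3S)-3-(benzyloxy)dodecanal | CCCCCCCCC[C@H](OCc1ccccc1)CC=O
F3 | step 4 | (5S)-5-(benzyloxy)tetradec-1-en-3-ol (both C3 epimers) | CCCCCCCCC[C@H](OCc1ccccc1)CC(O)C=C
F4 | step 7 | (3S,5S)-3-hydroxy-1-(4-hydroxy-3-methoxyphenyl)tetradecan-5-yl acetate | CCCCCCCCC[C@H](OC(C)=O)C[C@@H](O)CCc1ccc(O)c(OC)c1
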